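**Retrosynthetic overview**
- The oxirane is made last, by a catalyst-controlled epoxidation of the C10 vinyl group (the new step). Before that, the enal comes from allylic oxidation of the isopropenyl group and both angelates from acylation of a 6β,9α-diol.
- The cis-lactone and the trans C8/C9 oxygens come from a C8=C9 olefin: amide iodolactonisation (lactone ring), then iodide → β-epoxide → diaxial hydrolysis. The 6β-OH comes from hydride addition to a C6 ketone.
- The C7–C11 bond comes from an Eschenmoser–Claisen rearrangement with 1,3-chirality transfer from a 9β allylic alcohol.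
- The C10 quaternary centre comes from α′-methylation then α′-vinylation of an enone, anti to the C5 isopropenyl group.
- The carbocycle is bought as p-benzoquinone monoketal; C5 is set first by an asymmetric conjugate isopropenylation. Ring order: carbocycle (purchased), lactone (step 7), oxirane (step 13).

Assumption and convention: (R)-BINAP is taken to give the required C5 configuration by analogy with 2-cyclohexenone. Atoms carry the target's numbering (ring C5–C10; C1–C2 on C10; C11–C13 lactone carbons), and β is the face of the C10 methyl group.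

**Route**

Step 1
Reactants: 1 4,4-dimethoxycyclohexa-2,5-dien-1-one; 2 potassium trifluoro(prop-1-en-2-yl)borate
Product: 3 (R)-4,4-dimethoxy-5-(prop-1-en-2-yl)cyclohex-2-en-1-one
Conditions: [Rh(cod)2]BF4 (3 mol %), (R)-BINAP (3.3 mol %), Et3N, PhMe/H2O 10:1, 25 °C
Reagents that add atoms: none
Why: Asymmetric conjugate addition (Hayashi–Miyaura type) of the alkenyl trifluoroborate to one of the two homotopic enone arms of the achiral dienone, in which the [Rh(cod)2]BF4/(R)-BINAP catalyst selects the enantioface so that the isopropenyl group ends on the β-face of C5, while the more hindered mono-adduct does not react further.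

Step 2
Reactants: 3
Product: 5 (5R,6S)-4,4-dimethoxy-6-methyl-5-(prop-1-en-2-yl)cyclohex-2-en-1-one, via lithium dienolate 4 (not isolated)
Conditions: LiN(iPr)2, THF, −78 °C; MeI, −78 → −20 °C
Reagents that add atoms: iodomethane, CI
Why: Kinetic α′-enolate alkylation (the γ-carbon is a ketal, so no other enolate can form) places the methyl group trans to the neighbouring isopropenyl group, a centre that is deliberately erased and reset in step 3.

Step 3
Reactants: 5
Product: 7 (5S,6S)-4,4-dimethoxy-6-methyl-6-[2-(phenylsulfinyl)ethyl]-5-(prop-1-en-2-yl)cyclohex-2-en-1-one, via lithium enolate 6 (not isolated)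
Conditions: LiN(iPr)2, THF, −78 °C; phenyl vinyl sulfoxide, −78 → 0 °C; then AcOH
Reagents that add atoms: phenyl vinyl sulfoxide, C=CS(=O)c1ccccc1
Why: Michael addition of the fully substituted enolate to the vinyl sulfoxide (a vinyl cation equivalent) forms the C10 quaternary centre, the acceptor approaching the enolate face opposite the C5 isopropenyl group so that the two-carbon arm is α and the methyl group β.

Step 4
Reactants: 7
Product: 8 (5S,6S)-6-ethenyl-4,4-dimethoxy-6-methyl-5-(prop-1-en-2-yl)cyclohex-2-en-1-one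
Conditions: PhMe, NaHCO3 (solid), 110 °C
Reagents that add atoms: none
Why: Sulfoxide pyrolysis (thermal syn-elimination of benzenesulfenic acid) unmasks the vinyl group without touching any stereocentre.

Step 5
Reactants: 8
Product: 9 (1S,5S,6S)-6-ethenyl-4,4-dimethoxy-6-methyl-5-(prop-1-en-2-yl)cyclohex-2-en-1-ol
Conditions: NaBH4, CeCl3·7H2O, MeOH, −78 → −40 °C
Reagents that add atoms: none
Why: Luche 1,2-reduction in which hydride enters from the α-face, because the β-face of the carbonyl is screened by the C10 methyl and the C5 isopropenyl groups, giving the 9β-alcohol.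

Step 6
Reactants: 9
Product: 11 N,N-dimethyl-2-(5β-isopropenyl-6,6-dimethoxy-10β-methyl-10α-vinylcyclohex-8-en-7β-yl)acetamide, via ketene N,O-acetal 10 (not isolated)
Conditions: MeC(OMe)2NMe2, xylenes, 150 °C, sealed tube
Reagents that add atoms: N,N-dimethylacetamide dimethyl acetal, CN(C)C(C)(OC)OC
Why: Eschenmoser–Claisen rearrangement, a suprafacial [3,3] shift that trades the β-configured C9–O bond for a β C7–C11 bond (1,3-chirality transfer) and leaves the C8=C9 olefin, with no competing elimination because neither C10 nor C6 carries a hydrogen.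

Step 7
Reactants: 11
Product: 13 2-(8β-hydroxy-9α-iodo-5β-isopropenyl-6,6-dimethoxy-10β-methyl-10α-vinylcyclohex-7β-yl)acetic acid γ-lactone, via iminium lactone iodide 12 (not isolated)
Conditions: I2, NaHCO3, THF/H2O 2:1, 0 °C → rt, dark
Reagents that add atoms: iodine, II; water, O
Why: Iodolactonisation of the γ,δ-unsaturated amide, in which only the α-iodonium ion can be opened 5-exo at C8 by the β-tethered amide oxygen, so the cis-fused lactone (8β-O) and the trans-diaxial 9α-iodide are fixed while the isopropenyl and vinyl groups, lacking an internal nucleophile, are left alone.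

Step 8
Reactants: 13
Product: 17 2-(8β-hydroxy-9α-iodo-5β-isopropenyl-6,6-dimethoxy-10β-methyl-10α-vinylcyclohex-7β-yl)acrylic acid γ-lactone, via lithium lactone enolate 14 (not isolated), via Mannich base 15 (not isolated), via trimethylammonium iodide 16 (not isolated)
Conditions: LiN(iPr)2, THF, −78 °C; CH2=NMe2+ I−; then MeI, MeOH, rt; then NaHCO3 (aq)
Reagents that add atoms: N,N-dimethylmethyleneiminium iodide, C=[N+](C)C.[I-]
Why: Standard lactone α-methylenation (enolate Mannich reaction with Eschenmoser's salt, quaternisation, E1cB loss of trimethylamine), which touches no stereocentre and spares the 9α-iodide because it has no antiperiplanar hydrogen.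

Step 9
Reactants: 17
Product: 19 2-(8β,9α-dihydroxy-5β-isopropenyl-10β-methyl-6-oxo-10α-vinylcyclohex-7β-yl)acrylic acid 8-γ-lactone, via lithium epoxy acrylate 18 (not isolated)
Conditions: LiOH, THF/H2O, 0 °C → rt; then HClO4 (aq) to pH 1.5, rt
Reagents that add atoms: lithium hydroxide, [Li+].[OH-]; water, O
Why: Saponification frees the 8β-alkoxide, which displaces the antiperiplanar 9α-iodide to give the 8β,9β-epoxide, and on acidification water opens it trans-diaxially at C9 from the α-face (Fürst–Plattner rule) while the 8β-hydroxy acid relactonises and the ketal is hydrolysed, so C9 is inverted twice and ends as the 9α-alcohol.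

Step 10
Reactants: 19
Product: 20 2-(6β,8β,9α-trihydroxy-5β-isopropenyl-10β-methyl-10α-vinylcyclohex-7β-yl)acrylic acid 8-γ-lactone
Conditions: NaBH4, CeCl3·7H2O, MeOH, −78 → −30 °C
Reagents that add atoms: none
Why: Luche reduction of the C6 ketone only (the α-methylene lactone is spared), in which axial approach on the β-face is blocked by the syn-axial C10 methyl and C8 oxygen so that hydride adds from the α-face and gives the axial 6β-alcohol.

Step 11
Reactants: 20
Product: 22 6β,9α-di-O-angeloyl derivative of 20, via 9-O-angelate 21 (not isolated)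
Conditions: angelic acid, 2,4,6-trichlorobenzoyl chloride, Et3N, PhMe, rt; then 20, 80 °C
Reagents that add atoms: angelic acid, C/C=C(/C)C(=O)O
Why: Yamaguchi-type esterification with the preformed angelic 2,4,6-trichlorobenzoic mixed anhydride, run without a nucleophilic catalyst to preserve the Z geometry, acylates first the 9α- and then the more hindered 6β-hydroxyl with retention at both carbinol carbons.

Step 12
Reactants: 22
Product: 24 6β,9α-di-O-angeloyl-5β-(3-oxoprop-1-en-2-yl) vinyl lactone, via allylic alcohol 23 (not isolated)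
Conditions: SeO2 (0.5 equiv), tBuOOH, CH2Cl2, rt; then Dess–Martin periodinane, CH2Cl2
Reagents that add atoms: selenium dioxide, O=[Se]=O; tert-butyl hydroperoxide, CC(C)(C)OO
Why: SeO2 allylic oxidation (ene reaction then [2,3] shift) attacks only the electron-rich isopropenyl group at its methyl carbon, since the vinyl group has no allylic hydrogen and the other C=C bonds are conjugated and electron-poor, and Dess–Martin oxidation carries the allylic alcohol on to the 2-substituted acrolein.

Step 13
Reactants: 24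
Product: 25 target CNP0291490.2
Conditions: [Ti(L)(μ-O)]2 (5 mol %; L = salalen dianion from cis-1,2-diaminocyclohexane and 3-phenylsalicylaldehyde, the enantiomer that gives (R)-1,2-epoxyalkanes), 30% H2O2 (aq, 1.5 equiv), CH2Cl2, 0 °C → rt
Reagents that add atoms: hydrogen peroxide, OO
Why: Proposed new method: reagent-controlled epoxidation of a vinyl group on a quaternary stereocentre by a tetravalent-titanium salalen hydroperoxo species, which is electrophilic and therefore ignores the four conjugated, electron-poor C=C bonds, and which through the ligand N–H···O hydrogen bond and its aryl walls admits only an unsubstituted =CH2 terminus and delivers oxygen to the vinyl face that gives (1R) irrespective of the weak substrate bias of this freely rotating group, the closest known reaction being the [Ti(salalen)(μ-O)]2/H2O2 epoxidation of simple non-conjugated 1-alkenes such as vinylcyclohexane.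

**Compound list**

1 | 4,4-dimethoxycyclohexa-2,5-dien-1-one | COC1(OC)C=CC(=O)C=C1 | starting material
2 | potassium trifluoro(prop-1-en-2-yl)borate | C=C(C)[B-](F)(F)F.[K+] | starting material
3 | (R)-4,4-dimethoxy-5-(prop-1-en-2-yl)cyclohex-2-en-1-one | O=C1C=CC(OC)(OC)[C@@H](C(C)=C)C1 | intermediate
4 | lithium (3R)-4,4-dimethoxy-3-(prop-1-en-2-yl)cyclohexa-1,5-dien-1-olate | [Li+].[O-]C1=C[C@H](C(C)=C)C(OC)(OC)C=C1 | intermediate
5 | (5R,6S)-4,4-dimethoxy-6-methyl-5-(prop-1-en-2-yl)cyclohex-2-en-1-one (methyl trans to isopropenyl) | O=C1C=CC(OC)(OC)[C@@H](C(C)=C)[C@@H]1C | intermediate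
6 | lithium (3S)-4,4-dimethoxy-2-methyl-3-(prop-1-en-2-yl)cyclohexa-1,5-dien-1-olate | [Li+].[O-]C1=C(C)[C@H](C(C)=C)C(OC)(OC)C=C1 | intermediate
7 | (5S,6S)-4,4-dimethoxy-6-methyl-6-[2-(phenylsulfinyl)ethyl]-5-(prop-1-en-2-yl)cyclohex-2-en-1-one (both sulfur epimers) | O=C1C=CC(OC)(OC)[C@@H](C(C)=C)[C@]1(C)CCS(=O)c1ccccc1 | intermediate
8 | (5S,6S)-6-ethenyl-4,4-dimethoxy-6-methyl-5-(prop-1-en-2-yl)cyclohex-2-en-1-one | O=C1C=CC(OC)(OC)[C@@H](C(C)=C)[C@]1(C)C=C | intermediate
9 | (1S,5S,6S)-6-ethenyl-4,4-dimethoxy-6-methyl-5-(prop-1-en-2-yl)cyclohex-2-en-1-ol (9β-OH, cis to the C10 methyl) | O[C@H]1C=CC(OC)(OC)[C@@H](C(C)=C)[C@]1(C)C=C | intermediate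
10 | (1S,5S,6S)-1-{[1-(dimethylamino)ethenyl]oxy}-6-ethenyl-4,4-dimethoxy-6-methyl-5-(prop-1-en-2-yl)cyclohex-2-ene (ketene N,O-acetal of 9) | C=C(N(C)C)O[C@H]1C=CC(OC)(OC)[C@@H](C(C)=C)[C@]1(C)C=C | intermediate
11 | N,N-dimethyl-2-(5β-isopropenyl-6,6-dimethoxy-10β-methyl-10α-vinylcyclohex-8-en-7β-yl)acetamide | CN(C)C(=O)C[C@@H]1C=C[C@@](C)(C=C)[C@H](C(C)=C)C1(OC)OC | intermediate
12 | N,N-dimethyliminium iodide of lactone 13 (C12=N+Me2 in place of C12=O; 8β-O, 9α-I) | C1C(=[N+](C)C)O[C@H]2[C@@H]1C(OC)(OC)[C@@H](C(C)=C)[C@](C)(C=C)[C@@H]2I.[I-] | intermediate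
13 | 2-(8β-hydroxy-9α-iodo-5β-isopropenyl-6,6-dimethoxy-10β-methyl-10α-vinylcyclohex-7β-yl)acetic acid γ-lactone (cis-fused) | C1C(=O)O[C@H]2[C@@H]1C(OC)(OC)[C@@H](C(C)=C)[C@](C)(C=C)[C@@H]2I | intermediate
14 | lithium enolate of lactone 13 (C11=C12–OLi) | C1=C([O-])O[C@H]2[C@@H]1C(OC)(OC)[C@@H](C(C)=C)[C@](C)(C=C)[C@@H]2I.[Li+] | intermediate
15 | 11-[(dimethylamino)methyl] derivative of lactone 13 (C11 epimers) | CN(C)CC1C(=O)O[C@H]2[C@@H]1C(OC)(OC)[C@@H](C(C)=C)[C@](C)(C=C)[C@@H]2I | intermediate
16 | 11-[(trimethylammonio)methyl] derivative of lactone 13, iodide salt | C[N+](C)(C)CC1C(=O)O[C@H]2[C@@H]1C(OC)(OC)[C@@H](C(C)=C)[C@](C)(C=C)[C@@H]2I.[I-] | intermediate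
17 | 2-(8β-hydroxy-9α-iodo-5β-isopropenyl-6,6-dimethoxy-10β-methyl-10α-vinylcyclohex-7β-yl)acrylic acid γ-lactone | C=C1C(=O)O[C@H]2[C@@H]1C(OC)(OC)[C@@H](C(C)=C)[C@](C)(C=C)[C@@H]2I | intermediate
18 | lithium 2-(8β,9β-epoxy-5β-isopropenyl-6,6-dimethoxy-10β-methyl-10α-vinylcyclohex-7β-yl)acrylate | [Li+].[O-]C(=O)C(=C)[C@@H]1[C@@H]2O[C@@H]2[C@@](C)(C=C)[C@H](C(C)=C)C1(OC)OC | intermediate
19 | 2-(8β,9α-dihydroxy-5β-isopropenyl-10β-methyl-6-oxo-10α-vinylcyclohex-7β-yl)acrylic acid 8-γ-lactone | C=C1C(=O)O[C@H]2[C@@H]1C(=O)[C@@H](C(C)=C)[C@](C)(C=C)[C@@H]2O | intermediate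
20 | 2-(6β,8β,9α-trihydroxy-5β-isopropenyl-10β-methyl-10α-vinylcyclohex-7β-yl)acrylic acid 8-γ-lactone | C=C1C(=O)O[C@H]2[C@@H]1[C@@H](O)[C@@H](C(C)=C)[C@](C)(C=C)[C@@H]2O | intermediate
21 | 9α-O-angeloyl derivative of 20 (6β-OH free) | C=C1C(=O)O[C@H]2[C@@H]1[C@@H](O)[C@@H](C(C)=C)[C@](C)(C=C)[C@@H]2OC(=O)/C(C)=C\C | intermediate
22 | 6β,9α-di-O-angeloyl derivative of 20 | C=C1C(=O)O[C@H]2[C@@H]1[C@@H](OC(=O)/C(C)=C\C)[C@@H](C(C)=C)[C@](C)(C=C)[C@@H]2OC(=O)/C(C)=C\C | intermediate
23 | 22 with the C5 substituent oxidised to 3-hydroxyprop-1-en-2-yl | C=C1C(=O)O[C@H]2[C@@H]1[C@@H](OC(=O)/C(C)=C\C)[C@@H](C(=C)CO)[C@](C)(C=C)[C@@H]2OC(=O)/C(C)=C\C | intermediate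
24 | 22 with the C5 substituent oxidised to 3-oxoprop-1-en-2-yl (10α-vinyl enal) | C=C1C(=O)O[C@H]2[C@@H]1[C@@H](OC(=O)/C(C)=C\C)[C@@H](C(=C)C=O)[C@](C)(C=C)[C@@H]2OC(=O)/C(C)=C\C | intermediate
25 | CNP0291490.2: 24 with the 10α-vinyl group converted into the (R)-oxiranyl group | C=C1C(=O)O[C@H]2[C@@H]1[C@@H](OC(=O)/C(C)=C\C)[C@@H](C(=C)C=O)[C@](C)([C@@H]1CO1)[C@@H]2OC(=O)/C(C)=C\C | target

**Step count and risk**

Total step count: 13. Longest linear sequence: 13 steps (fully linear from 1).

Three steps most likely to fail: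

Step 6 (Eschenmoser–Claisen). The new C–C bond has to form next to the ketal carbon and syn to the C5 isopropenyl group, so the rearrangement may be slow or low-yielding. The fallback sets out from 8 and returns to the route at 13; it attaches the side chain while C7 is trigonal and then creates the stereocentre by delivering hydride instead of carbon. Fluoride-catalysed Mukaiyama–Michael addition of 1-(tert-butyldimethylsilyloxy)-1-methoxyethene to 8 (tris(dimethylamino)sulfonium difluorotrimethylsilicate cat., THF) gives the silyl enol ether F1, whose C7 configuration does not matter. Saegusa oxidation (Pd(OAc)2, MeCN) gives the 7-substituted enone F2. Conjugate reduction with [(Ph3P)CuH]6 adds hydride axially from the α-face, anti to the isopropenyl group, and gives the 7β-substituted ketone F3. KN(SiMe3)2 and PhNTf2 give the enol triflate F4, which can only form toward C8. Pd(OAc)2, PPh3, HCO2H and nBu3N reduce it to the olefin ester F5. LiOH gives the acid F6, which is iodolactonised (I2, NaHCO3, MeCN/H2O) to 13.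

Step 11 (double angeloylation). Both hydroxyls are axial and hindered; Z → E isomerisation and lactone migration to the 6-oxygen are possible at 80 °C. The fallback sets out from 20 and returns at 22; it makes the Z olefins after the acylation. Both hydroxyls are esterified with the small, non-isomerisable 2-[bis(2,2,2-trifluoroethoxy)phosphoryl]propanoic acid (dicyclohexylcarbodiimide, DMAP cat., CH2Cl2) to give the bis(phosphonopropionate) F7. A Still–Gennari olefination with acetaldehyde (KN(SiMe3)2, 18-crown-6, THF, −78 °C) then builds both (Z)-2-methylbut-2-enoates and gives 22.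

Step 13 (the proposed new epoxidation). The vinyl group is neopentylic and the catalyst may be too slow or too weakly face-selective. The fallback uses known chemistry, sets out from 24 and returns at 25. Unselective electrophilic epoxidation with methyl(trifluoromethyl)dioxirane (CH2Cl2, −20 °C; again only the vinyl group reacts) gives 25 mixed with its C1 epimer F8. Hydrolytic kinetic resolution of this mixture with (R,R)-(salen)Co(OAc) (trivalent cobalt; salen = N,N′-bis(3,5-di-tert-butylsalicylidene)-1,2-cyclohexanediamine dianion; the enantiomer expected by precedent to hydrolyse (S)-configured monoalkyl oxiranes) and 0.55 equiv H2O converts F8 into the diol F9. F9 is removed by chromatography from unchanged 25.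

**Further compounds**

F1 | step 6 | methyl 2-[9-(tert-butyldimethylsilyloxy)-5β-isopropenyl-6,6-dimethoxy-10β-methyl-10α-vinylcyclohex-8-en-7α-yl]acetate | COC(=O)C[C@H]1C=C(O[Si](C)(C)C(C)(C)C)[C@@](C)(C=C)[C@H](C(C)=C)C1(OC)OC
F2 | step 6 | methyl 2-(5β-isopropenyl-6,6-dimethoxy-10β-methyl-9-oxo-10α-vinylcyclohex-7-en-7-yl)acetate | COC(=O)CC1=CC(=O)[C@@](C)(C=C)[C@H](C(C)=C)C1(OC)OC
F3 | step 6 | methyl 2-(5β-isopropenyl-6,6-dimethoxy-10β-methyl-9-oxo-10α-vinylcyclohex-7β-yl)acetate | COC(=O)C[C@@H]1CC(=O)[C@@](C)(C=C)[C@H](C(C)=C)C1(OC)OC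
F4 | step 6 | methyl 2-[5β-isopropenyl-6,6-dimethoxy-10β-methyl-9-(trifluoromethylsulfonyloxy)-10α-vinylcyclohex-8-en-7β-yl]acetate | COC(=O)C[C@@H]1C=C(OS(=O)(=O)C(F)(F)F)[C@@](C)(C=C)[C@H](C(C)=C)C1(OC)OC
F5 | step 6 | methyl 2-(5β-isopropenyl-6,6-dimethoxy-10β-methyl-10α-vinylcyclohex-8-en-7β-yl)acetate | COC(=O)C[C@@H]1C=C[C@@](C)(C=C)[C@H](C(C)=C)C1(OC)OC
F6 | step 6 | 2-(5β-isopropenyl-6,6-dimethoxy-10β-methyl-10α-vinylcyclohex-8-en-7β-yl)acetic acid | OC(=O)C[C@@H]1C=C[C@@](C)(C=C)[C@H](C(C)=C)C1(OC)OC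
F7 | step 11 | 6β,9α-bis-O-{2-[bis(2,2,2-trifluoroethoxy)phosphoryl]propanoyl} derivative of 20 | C=C1C(=O)O[C@H]2[C@@H]1[C@@H](OC(=O)C(C)P(=O)(OCC(F)(F)F)OCC(F)(F)F)[C@@H](C(C)=C)[C@](C)(C=C)[C@@H]2OC(=O)C(C)P(=O)(OCC(F)(F)F)OCC(F)(F)F
F8 | step 13 | C1 epimer of 25 ((S)-oxiranyl) | C=C1C(=O)O[C@H]2[C@@H]1[C@@H](OC(=O)/C(C)=C\C)[C@@H](C(=C)C=O)[C@](C)([C@H]1CO1)[C@@H]2OC(=O)/C(C)=C\C
F9 | step 13 | 1,2-diol from hydrolysis of F8 | C=C1C(=O)O[C@H]2[C@@H]1[C@@H](OC(=O)/C(C)=C\C)[C@@H](C(=C)C=O)[C@](C)([C@H](O)CO)[C@@H]2OC(=O)/C(C)=C\C
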